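**Assumptions:** (R)-but-3-yn-2-ol, ethyl (S)-lactate, 4-bromo-2-methoxyphenol and a THF solution of 3,4-dimethoxyphenylmagnesium bromide are bought. Minor diastereomers are separated by chromatography or HPLC.

## Retrosynthetic overview
1. Manassantin A is cut at the two ArO–CH(Me) bonds (Mitsunobu inversion with the (S)-lactamide made from ethyl (S)-lactate) and at the two benzylic carbinols (Felkin reduction of α-aryloxy aryl ketones made from Weinreb amides). This leaves a C2-symmetric bisphenol 2,5-diaryl-3,4-dimethyltetrahydrofuran.
2. The only non-aromatic ring, the THF, is closed by 5-exo SN2 of a C4 alkoxide on a C1 benzylic mesylate, with inversion at C1. The two aryl groups come from ArMgBr additions: Felkin addition to an aldehyde, then a Weinreb ketone synthesis.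
3. The 2,3-dimethyl-1,4-dicarbonyl skeleton comes from an Ireland–Claisen [3,3] rearrangement of the propionate of (R,E)-pent-3-en-2-ol, which is made from (R)-but-3-yn-2-ol. The new C–C bond and both methyl stereocentres are set by chirality transfer through a chair transition state.
4. Order of events: [3,3] rearrangement, Weinreb amide, ozonolysis, two ArMgBr additions with ketone reduction, THF closure, debenzylation, then the side arms (Mitsunobu, Weinreb ketone, reduction).

## Route

**Step 1**
Reactants: **1** (R)-but-3-yn-2-ol; **2** iodomethane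
Product: **3** (R)-pent-3-yn-2-ol
Conditions: n-BuLi (2.2 equiv), THF, −78 → 0 °C; then MeI (1.1 equiv), DMPU, −78 °C → rt
Reagents that add atoms: iodomethane, CI
Why: In the alkoxide/acetylide dianion the acetylide carbon is the nucleophilic site and is methylated by SN2, while the carbinol stereocentre is untouched.

**Step 2**
Reactants: **3**
Product: **4** (2R,3E)-pent-3-en-2-ol
Conditions: Red-Al, THF, 0 °C → rt; aqueous Rochelle salt work-up
Reagents that add atoms: none
Why: Alkoxide-directed trans-hydroalumination of the propargylic alcohol followed by protonolysis gives the E-allylic alcohol, with the carbinol centre retained.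

**Step 3**
Reactants: **4**; **5** propionyl chloride
Product: **6** (2R,3E)-pent-3-en-2-yl propanoate
Conditions: pyridine, DMAP (cat.), CH2Cl2, 0 °C
Reagents that add atoms: propionyl chloride, CCC(=O)Cl
Why: Simple O-acylation gives the Claisen substrate without touching the stereocentre or the alkene.

**Step 4**
Reactants: **6**
Product: **7** (2R,3S,4E)-2,3-dimethylhex-4-enoic acid
Conditions: LDA, THF/HMPA (4:1), −78 °C; TBSCl; warm to rt, 12 h; aqueous HCl work-up
Reagents that add atoms: none (the TBS group is lost on hydrolysis of the silyl ester)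
Why: Ireland–Claisen [3,3] rearrangement. LDA in THF/HMPA gives the Z(O)-enolate, so the ketene acetal methyl and the E-alkene methyl are both pseudo-equatorial in the chair. The carbinol methyl is also equatorial, so the (R) carbinol transfers its chirality to give the syn-(2R,3S) acid and a new E-alkene, forming the C2–C3 bond.

**Step 5**
Reactants: **7**; **8** N,O-dimethylhydroxylamine hydrochloride
Product: **9** (2R,3S,4E)-N-methoxy-N,2,3-trimethylhex-4-enamide
Conditions: EDC·HCl, HOBt, i-Pr2NEt, CH2Cl2, rt
Reagents that add atoms: N,O-dimethylhydroxylamine hydrochloride, CNOC.Cl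
Why: Mild carbodiimide coupling gives the Weinreb amide without epimerising the β-branched α-centre.

**Step 6**
Reactants: **9**
Product: **10** (2R,3R)-N-methoxy-N,2,3-trimethyl-4-oxobutanamide
Conditions: O3, CH2Cl2, −78 °C; then Me2S, −78 °C → rt
Reagents that add atoms: ozone, [O-][O+]=O
Why: Ozonolysis cleaves the disubstituted alkene and leaves the Weinreb amide intact; the aldehyde is used crude and promptly to avoid epimerisation of its α-methyl centre (the descriptor changes from 3S to 3R only because the CIP priorities change, not the geometry).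

**Step 7**
Reactants: **11** 4-bromo-2-methoxyphenol; **12** benzyl bromide
Product: **13** 1-(benzyloxy)-4-bromo-2-methoxybenzene
Conditions: K2CO3, acetone, reflux
Reagents that add atoms: benzyl bromide, BrCc1ccccc1
Why: Williamson O-benzylation protects the phenol as an ether that survives Grignard, hydride, mesylation and fluoride conditions.

**Step 8**
Reactants: **13**
Product: **14** [4-(benzyloxy)-3-methoxyphenyl]magnesium bromide
Conditions: Mg turnings, I2 (cat.), THF, 50 °C; used as a THF solution
Reagents that add atoms: magnesium, [Mg]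
Why: Oxidative insertion of Mg into the aryl C–Br bond gives the Grignard reagent, and the benzyl ether is inert.

**Step 9**
Reactants: **10**; **14**
Product: **15** (2R,3R,4S)-4-[4-(benzyloxy)-3-methoxyphenyl]-4-hydroxy-N-methoxy-N,2,3-trimethylbutanamide
Conditions: **14** (1.1 equiv), THF, −78 °C; sat. NH4Cl added at −78 °C
Reagents that add atoms: **14**, COc1cc([Mg]Br)ccc1OCc1ccccc1
Why: The aldehyde reacts much faster than the Weinreb amide, and Felkin–Anh addition (Grignard addition to an α-methyl aldehyde, nucleophile anti to the CH(Me)CON chain) sets the carbinol as (S) as the major diastereomer (about 3:1).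

**Step 10**
Reactants: **15**; **16** tert-butyldimethylsilyl triflate
Product: **17** (2R,3R,4S)-4-[4-(benzyloxy)-3-methoxyphenyl]-4-[(tert-butyldimethylsilyl)oxy]-N-methoxy-N,2,3-trimethylbutanamide
Conditions: TBSOTf, 2,6-lutidine, CH2Cl2, −78 → 0 °C; chromatographic removal of the minor 4R epimer
Reagents that add atoms: TBSOTf, CC(C)(C)[Si](C)(C)OS(=O)(=O)C(F)(F)F
Why: Silylation protects the future ring oxygen, prevents γ-lactonisation onto the amide, and makes the Felkin/anti-Felkin epimers easy to separate.

**Step 11**
Reactants: **17**; **14**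
Product: **18** (2R,3R,4S)-1,4-bis[4-(benzyloxy)-3-methoxyphenyl]-4-[(tert-butyldimethylsilyl)oxy]-2,3-dimethylbutan-1-one
Conditions: **14** (2.5 equiv), THF, 0 °C → rt; NH4Cl quench
Reagents that add atoms: **14**, COc1cc([Mg]Br)ccc1OCc1ccccc1
Why: Weinreb ketone synthesis, where the stable chelated tetrahedral intermediate stops at the ketone and leaves the stereocentres intact.

**Step 12**
Reactants: **18**
Product: **19** (1R,2R,3R,4S)-1,4-bis[4-(benzyloxy)-3-methoxyphenyl]-4-[(tert-butyldimethylsilyl)oxy]-2,3-dimethylbutan-1-ol
Conditions: L-Selectride, THF, −78 °C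
Reagents that add atoms: none
Why: Felkin–Anh reduction of the α-methyl aryl ketone, with the bulky hydride delivered anti to the large C3 substituent, sets C1-OH as (R); this is the centre inverted in Step 13.

**Step 13**
Reactants: **19**
Product: **20** (2S,3R,4R,5S)-2,5-bis[4-(benzyloxy)-3-methoxyphenyl]-3,4-dimethyltetrahydrofuran
Conditions: Ms2O, Et3N, CH2Cl2, −40 °C; then TBAF, THF, −40 °C → rt (one pot, mesylate not isolated)
Reagents that add atoms: none (the Ms and TBS groups are both lost)
Why: Ms2O avoids a chloride source that could give double inversion at the benzylic carbon. Fluoride then releases the C4 alkoxide, which closes the ring by 5-exo-tet SN2 on the C1 benzylic mesylate. Inversion converts C1 from R to S, C4 (S) is retained, and the result is the required 2,3-cis, 3,4-trans, 4,5-cis, 2,5-trans core.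

**Step 14**
Reactants: **20**
Product: **21** 4,4′-[(2S,3R,4R,5S)-3,4-dimethyloxolane-2,5-diyl]bis(2-methoxyphenol)
Conditions: H2 (1 atm), 10% Pd/C, EtOAc, rt, monitored by TLC and stopped at full debenzylation
Reagents that add atoms: none
Why: Hydrogenolysis of the aryl benzyl ethers is much faster than cleavage of the THF C–O bonds, so brief exposure frees both phenols.

**Step 15**
Reactants: **22** ethyl (S)-lactate; **8** N,O-dimethylhydroxylamine hydrochloride
Product: **23** (S)-2-hydroxy-N-methoxy-N-methylpropanamide
Conditions: i-PrMgCl (3 equiv), THF, −20 → 0 °C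
Reagents that add atoms: N,O-dimethylhydroxylamine hydrochloride, CNOC.Cl
Why: Magnesium amide aminolysis of the ester gives the Weinreb lactamide without racemising the α-hydroxy centre.

**Step 16**
Reactants: **21**; **23** (2.6 equiv)
Product: **24** (2R,2′R)-2,2′-{[(2S,3R,4R,5S)-3,4-dimethyloxolane-2,5-diyl]bis(2-methoxy-4,1-phenylene)bis(oxy)}bis(N-methoxy-N-methylpropanamide)
Conditions: PPh3 (3 equiv), DIAD (3 equiv), THF, 0 °C → rt
Reagents that add atoms: none beyond reactant **23**
Why: Mitsunobu SN2 of the phenol on the activated secondary α-hydroxy amide inverts (S) to (R) at each ether carbon.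

**Step 17**
Reactants: **24**; **25** (3,4-dimethoxyphenyl)magnesium bromide (5 equiv)
Product: **26** (2R,2′R)-2,2′-{[(2S,3R,4R,5S)-3,4-dimethyloxolane-2,5-diyl]bis(2-methoxy-4,1-phenylene)bis(oxy)}bis[1-(3,4-dimethoxyphenyl)propan-1-one]
Conditions: THF, 0 °C, 1 h; cold NH4Cl quench
Reagents that add atoms: **25**, COc1ccc([Mg]Br)cc1OC
Why: Double Weinreb ketone synthesis, with the chelated tetrahedral intermediate preventing over-addition and α-epimerisation before quench, and no other electrophile present.

**Step 18**
Reactants: **26**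
Product: **27** manassantin A
Conditions: L-Selectride, THF, −78 °C; HPLC purification of the (R,R,R,R) isomer
Reagents that add atoms: none
Why: In the Felkin–Anh polar model the α-aryloxy group sits perpendicular to the carbonyl and anti to the incoming bulky hydride, which gives the (R)-benzylic alcohol next to each (R)-aryloxy carbon (the threo arrangement) at both arms.

## Compound list
1 | (R)-but-3-yn-2-ol | C#C[C@@H](C)O | starting material
2 | iodomethane | CI | starting material
3 | (R)-pent-3-yn-2-ol | CC#C[C@@H](C)O | intermediate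
4 | (2R,3E)-pent-3-en-2-ol | C/C=C/[C@@H](C)O | intermediate
5 | propionyl chloride | CCC(=O)Cl | starting material
6 | (2R,3E)-pent-3-en-2-yl propanoate | CCC(=O)O[C@H](C)/C=C/C | intermediate
7 | (2R,3S,4E)-2,3-dimethylhex-4-enoic acid | OC(=O)[C@H](C)[C@@H](C)/C=C/C | intermediate
8 | N,O-dimethylhydroxylamine hydrochloride | CNOC.Cl | starting material
9 | (2R,3S,4E)-N-methoxy-N,2,3-trimethylhex-4-enamide | CON(C)C(=O)[C@H](C)[C@@H](C)/C=C/C | intermediate
10 | (2R,3R)-N-methoxy-N,2,3-trimethyl-4-oxobutanamide | CON(C)C(=O)[C@H](C)[C@@H](C)C=O | intermediate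
11 | 4-bromo-2-methoxyphenol | COc1cc(Br)ccc1O | starting material
12 | benzyl bromide | BrCc1ccccc1 | starting material
13 | 1-(benzyloxy)-4-bromo-2-methoxybenzene | COc1cc(Br)ccc1OCc1ccccc1 | intermediate
14 | [4-(benzyloxy)-3-methoxyphenyl]magnesium bromide | COc1cc([Mg]Br)ccc1OCc1ccccc1 | intermediate
15 | (2R,3R,4S)-4-[4-(benzyloxy)-3-methoxyphenyl]-4-hydroxy-N-methoxy-N,2,3-trimethylbutanamide | CON(C)C(=O)[C@H](C)[C@@H](C)[C@H](O)c1ccc(OCc2ccccc2)c(OC)c1 | intermediate
16 | tert-butyldimethylsilyl triflate | CC(C)(C)[Si](C)(C)OS(=O)(=O)C(F)(F)F | starting material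
17 | TBS ether of 15 | CON(C)C(=O)[C@H](C)[C@@H](C)[C@H](O[Si](C)(C)C(C)(C)C)c1ccc(OCc2ccccc2)c(OC)c1 | intermediate
18 | (2R,3R,4S)-1,4-bis[4-(benzyloxy)-3-methoxyphenyl]-4-OTBS-2,3-dimethylbutan-1-one | COc1cc(ccc1OCc1ccccc1)C(=O)[C@H](C)[C@@H](C)[C@H](O[Si](C)(C)C(C)(C)C)c1ccc(OCc2ccccc2)c(OC)c1 | intermediate
19 | (1R,2R,3R,4S)-1,4-bis[4-(benzyloxy)-3-methoxyphenyl]-4-OTBS-2,3-dimethylbutan-1-ol | COc1cc(ccc1OCc1ccccc1)[C@H](O)[C@H](C)[C@@H](C)[C@H](O[Si](C)(C)C(C)(C)C)c1ccc(OCc2ccccc2)c(OC)c1 | intermediate
20 | (2S,3R,4R,5S)-2,5-bis(4-benzyloxy-3-methoxyphenyl)-3,4-dimethyltetrahydrofuran | COc1cc(ccc1OCc1ccccc1)[C@H]1O[C@H](c2ccc(OCc3ccccc3)c(OC)c2)[C@H](C)[C@H]1C | intermediate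
21 | bisphenol THF core | COc1cc(ccc1O)[C@H]1O[C@H](c2ccc(O)c(OC)c2)[C@H](C)[C@H]1C | intermediate
22 | ethyl (S)-lactate | CCOC(=O)[C@H](C)O | starting material
23 | (S)-2-hydroxy-N-methoxy-N-methylpropanamide | C[C@H](O)C(=O)N(C)OC | intermediate
24 | bis(aryloxy Weinreb amide) | COc1cc(ccc1O[C@H](C)C(=O)N(C)OC)[C@H]1O[C@H](c2ccc(O[C@H](C)C(=O)N(C)OC)c(OC)c2)[C@H](C)[C@H]1C | intermediate
25 | (3,4-dimethoxyphenyl)magnesium bromide | COc1ccc([Mg]Br)cc1OC | starting material
26 | bis(α-aryloxy aryl ketone) | COc1ccc(cc1OC)C(=O)[C@@H](C)Oc1ccc(cc1OC)[C@H]1O[C@H](c2ccc(O[C@H](C)C(=O)c3ccc(OC)c(OC)c3)c(OC)c2)[C@H](C)[C@H]1C | intermediate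
27 | manassantin A | COc1ccc([C@@H](O)[C@@H](C)Oc2ccc([C@H]3O[C@H](c4ccc(O[C@H](C)[C@H](O)c5ccc(OC)c(OC)c5)c(OC)c4)[C@H](C)[C@H]3C)cc2OC)cc1OC | target

**Total steps:** 18, including the side preparations in Steps 7–8 (aryl Grignard) and Step 15 (lactamide).
**Longest linear sequence:** 15 steps (Steps 1–6, 9–14, 16–18).

## Three steps most likely to fail
1. **Step 13 (ring closure by SN2 at an electron-rich benzylic mesylate).** The mesylate may ionise (SN1 scrambling) or eliminate to the styrene.
2. **Step 9 (Felkin arylation of the 2,3-syn α,β-dimethyl aldehyde).** Selectivity may be modest, and the aldehyde can epimerise.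
   Fallback: build the C4 carbinol by ketone reduction instead of aldehyde addition. Oxidise the crude carbinol mixture with Dess–Martin periodinane to the single γ-keto Weinreb amide, then reduce it with Zn(BH4)2 (chelation) or L-Selectride (Felkin). The two hydrides are expected to give complementary diastereomer ratios, so the desired (4S) alcohol can be enriched and the other epimer recycled through the ketone.
3. **Step 18 (final diastereoselective reduction at both arms).** Chelation pathways would give the erythro (1S,2R-type) isomer, and the overall yield falls with the square of the per-arm selectivity.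
   Fallback: prepare the side arm separately. Reduce (S)-2-benzyloxy-1-(3,4-dimethoxyphenyl)propan-1-one with Zn(BH4)2 (chelation control) to give the (1R,2S) alcohol. Protect the benzylic OH as its TBS ether and remove the benzyl group by hydrogenolysis. Couple the resulting secondary alcohol to bisphenol **21** by Mitsunobu with inversion (S to R at the aryloxy carbon), then remove the TBS group with TBAF.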